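**Plan**

1. Ring positions: C1 = C(OH)CH3, C2 = quaternary carbon (CH3 and polyene chain), C3 = CH with the hydroxypropyl arm, C4 = alkylidene carbon, C5 and C6 = CH2. The C1 hydroxyl oxygen lies 1,4 across the cyclohexane from C4, the β-carbon of the enal, so the target is the E1cB-opened (retro-oxa-Michael) form of a 7-oxabicyclo[2.2.1]heptane.
2. Retrosynthetic cuts in order: the C4=C exocyclic alkene together with a C4–O bridge; then C4–C5 and C6–C1 together, by [3+2] cycloaddition of the five-membered carbonyl ylide O/C1/C2/C3/C4 with ethylene; then C2–C3 by Gosteli–Claisen rearrangement; last the chain terminus.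
3. Forward: (2E,6E)-farnesyl acetate is extended to a C21 polyprenol; its allyl vinyl ether rearranges to set C2 and C3. The polyprenol's own CH2O–CH= end becomes the vinyl group and then, by Wacker oxidation, the CH3–C(=O) pair that ends as CH3–C1(OH).
4. The α-keto ester becomes a diazo ester; ylide formation and ethylene cycloaddition close the cyclohexane as an oxygen-bridged bicycle. The bridgehead ester is converted to a metalated nitrile that expels the bridge, and nitrile reduction with desilylation finishes.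
5. Stereochemistry: absolute configuration from the chiral copper bis(oxazoline) catalyst of the Claisen step; C2/C3 relative configuration from its chair transition state; C1 from ethylene adding to the ylide face away from both chains; the (Z)-enal from the elimination of the slender nitrile anion; the (E)-chain alkenes from farnesol and the SeO2 oxidation.

Key step: step 11

Remark: the (R,R) ligand is taken to give the (3R,4R) keto ester 15; the facial sense has to be confirmed on the first run, and the (S,S) ligand is used if it is opposite.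

**Route**

Step 1
Reactants: 1 (2E,6E)-farnesyl acetate
Product: 2 (2E,6E,10E)-12-hydroxy-3,7,11-trimethyldodeca-2,6,10-trien-1-yl acetate
Conditions: SeO2 (cat.), t-BuOOH, salicylic acid (cat.), CH2Cl2, rt
Reagents that add atoms: selenium dioxide, O=[Se]=O (catalytic oxygen carrier); tert-butyl hydroperoxide, CC(C)(C)OO
Why: SeO2 allylic oxidation (ene reaction, then [2,3]-sigmatropic shift) should attack the (E)-methyl of the terminal trisubstituted alkene, the acetate end being deactivated, and give the (E)-allylic alcohol.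

Step 2
Reactants: 2 (2E,6E,10E)-12-hydroxy-3,7,11-trimethyldodeca-2,6,10-trien-1-yl acetate
Product: 3 (2E,6E,10E)-12-bromo-3,7,11-trimethyldodeca-2,6,10-trien-1-yl acetate
Conditions: CBr4, PPh3, CH2Cl2, 0 °C
Reagents that add atoms: carbon tetrabromide, BrC(Br)(Br)Br
Why: the Appel reaction should convert the primary allylic alcohol into the bromide under neutral conditions without allylic transposition or loss of the acetate.

Step 3
Reactants: 3 (2E,6E,10E)-12-bromo-3,7,11-trimethyldodeca-2,6,10-trien-1-yl acetate; 4 3-methylbutan-2-one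
Product: 6 (6E,10E,14E)-16-hydroxy-2,6,10,14-tetramethylhexadeca-6,10,14-trien-3-one, via keto acetate 5 (not isolated)
Conditions: LiN(iPr)2, THF, −78 °C; then 3, −78 to 0 °C; then MeOH, K2CO3, rt
Reagents that add atoms: none
Why: the kinetic lithium enolate (deprotonated at CH3) should be alkylated by SN2 displacement at the primary allylic bromide, and methanolysis in the same flask then frees the allylic alcohol.

Step 4
Reactants: 6 (6E,10E,14E)-16-hydroxy-2,6,10,14-tetramethylhexadeca-6,10,14-trien-3-one
Product: 7 (2E,6E,10E)-3,7,11,15-tetramethyl-14-methylidenehexadeca-2,6,10-trien-1-ol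
Conditions: Ph3PCH3Br, KOtBu (excess), THF, 0 °C to rt
Reagents that add atoms: methyltriphenylphosphonium bromide, C[P+](c1ccccc1)(c1ccccc1)c1ccccc1.[Br-]
Why: Wittig methylenation of the isopropyl ketone should install the 1,1-disubstituted alkene, an extra equivalent of ylide covering the free hydroxyl.

Step 5
Reactants: 7 (2E,6E,10E)-3,7,11,15-tetramethyl-14-methylidenehexadeca-2,6,10-trien-1-ol; 8 bromoacetic acid
Product: 10 methyl 2-{[(2E,6E,10E)-3,7,11,15-tetramethyl-14-methylidenehexadeca-2,6,10-trien-1-yl]oxy}acetate, via sodium carboxylate 9 (not isolated)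
Conditions: NaH, THF, 0 °C to reflux; then MeI, DMF, rt
Reagents that add atoms: iodomethane, CI
Why: Williamson etherification of the sodium alkoxide with sodium bromoacetate, followed by O-methylation of the carboxylate in the same flask, should give the allyloxyacetate.

Step 6
Reactants: 10 methyl 2-{[(2E,6E,10E)-3,7,11,15-tetramethyl-14-methylidenehexadeca-2,6,10-trien-1-yl]oxy}acetate; 11 4-[(tert-butyldimethylsilyl)oxy]butanal
Product: 12 methyl 6-[(tert-butyldimethylsilyl)oxy]-3-hydroxy-2-{[(2E,6E,10E)-3,7,11,15-tetramethyl-14-methylidenehexadeca-2,6,10-trien-1-yl]oxy}hexanoate (mixture of diastereomers)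
Conditions: LiN(iPr)2, THF, −78 °C; then 11, −78 °C; aq. NH4Cl
Reagents that add atoms: none
Why: aldol addition of the lithium ester enolate at −78 °C, below the temperature at which the competing [2,3]-Wittig shift of the allyloxy enolate sets in; both new centres are removed in the next step.

Step 7
Reactants: 12 methyl 6-[(tert-butyldimethylsilyl)oxy]-3-hydroxy-2-{[(2E,6E,10E)-3,7,11,15-tetramethyl-14-methylidenehexadeca-2,6,10-trien-1-yl]oxy}hexanoate
Product: 14 methyl (2Z)-6-[(tert-butyldimethylsilyl)oxy]-2-{[(2E,6E,10E)-3,7,11,15-tetramethyl-14-methylidenehexadeca-2,6,10-trien-1-yl]oxy}hex-2-enoate, via mesylate 13 (not isolated)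
Conditions: MsCl, Et3N, CH2Cl2, 0 °C; then DBU, rt; chromatographic removal of the minor (E) isomer
Reagents that add atoms: none
Why: mesylation and DBU-mediated E1cB elimination should give the 2-alkoxy enoate, the (Z) isomer (chain trans to the ester) being expected to predominate.

Step 8
Reactants: 14 methyl (2Z)-6-[(tert-butyldimethylsilyl)oxy]-2-{[(2E,6E,10E)-3,7,11,15-tetramethyl-14-methylidenehexadeca-2,6,10-trien-1-yl]oxy}hex-2-enoate
Product: 15 methyl (3R,4R,7E,11E)-3-{3-[(tert-butyldimethylsilyl)oxy]propyl}-4-ethenyl-4,8,12,16-tetramethyl-15-methylidene-2-oxoheptadeca-7,11-dienoate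
Conditions: [Cu((R,R)-tBu-box)(H2O)2](SbF6)2 (5 mol %), CH2Cl2, rt
Reagents that add atoms: none
Why: Gosteli–Claisen ([3,3]-sigmatropic) rearrangement with two-point binding of the ether and ester oxygens to the chiral divalent copper bis(oxazoline) complex should pass through a chair with the (Z)-enol ether substituent axial and the (E)-allyl chain equatorial, which fixes the relative configuration of future ring carbons C2 (quaternary) and C3, while the ligand selects the enol ether face and so the absolute configuration.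

Step 9
Reactants: 15 methyl (3R,4R,7E,11E)-3-{3-[(tert-butyldimethylsilyl)oxy]propyl}-4-ethenyl-4,8,12,16-tetramethyl-15-methylidene-2-oxoheptadeca-7,11-dienoate
Product: 16 methyl (3R,4S,7E,11E)-4-acetyl-3-{3-[(tert-butyldimethylsilyl)oxy]propyl}-4,8,12,16-tetramethyl-15-methylidene-2-oxoheptadeca-7,11-dienoate
Conditions: PdCl2 (10 mol %), CuCl (1 equiv), O2 (1 atm), DMF/H2O 7:1, rt
Reagents that add atoms: water, O
Why: Tsuji–Wacker oxidation with divalent palladium should convert only the monosubstituted vinyl group (Markovnikov) into the methyl ketone, the 1,1-disubstituted and trisubstituted alkenes being far less reactive.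

Step 10
Reactants: 16 methyl (3R,4S,7E,11E)-4-acetyl-3-{3-[(tert-butyldimethylsilyl)oxy]propyl}-4,8,12,16-tetramethyl-15-methylidene-2-oxoheptadeca-7,11-dienoate
Product: 18 methyl (3R,4S,7E,11E)-4-acetyl-2-diazo-3-{3-[(tert-butyldimethylsilyl)oxy]propyl}-4,8,12,16-tetramethyl-15-methylideneheptadeca-7,11-dienoate, via tosylhydrazone 17 (not isolated)
Conditions: TsNHNH2 (1.0 equiv), CH2Cl2, rt; then DBU, 0 °C
Reagents that add atoms: 4-methylbenzenesulfonohydrazide, Cc1ccc(cc1)S(=O)(=O)NN
Why: the activated α-keto ester carbonyl should condense with the hydrazide in preference to the neopentyl-type methyl ketone, and DBU then expels sulfinate (Bamford–Stevens) to give the α-diazo ester.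

Step 11
Reactants: 18 methyl (3R,4S,7E,11E)-4-acetyl-2-diazo-3-{3-[(tert-butyldimethylsilyl)oxy]propyl}-4,8,12,16-tetramethyl-15-methylideneheptadeca-7,11-dienoate; 19 ethylene
Product: 21 methyl (1S,2R,3S,4R)-2-{3-[(tert-butyldimethylsilyl)oxy]propyl}-3,4-dimethyl-3-[(3E,7E)-4,8,12-trimethyl-11-methylidenetrideca-3,7-dien-1-yl]-7-oxabicyclo[2.2.1]heptane-1-carboxylate, via carbonyl ylide 20 (not isolated)
Conditions: Rh2(OPiv)4 (1 mol %), ethylene (2 bar), CH2Cl2, −78 to −30 °C, slow addition of 18
Reagents that add atoms: none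
Why: Rh2(OPiv)4 turns the diazo ester into a rhodium carbenoid whose carbon is attacked by the oxygen of the methyl ketone to give the five-membered cyclic carbonyl ylide 20, and this 1,3-dipole adds ethylene across its two carbon termini in a concerted suprafacial [3+2] cycloaddition that forms the C4–C5 and C6–C1 bonds at once. The closest known reaction type is the tandem carbonyl ylide formation and 1,3-dipolar cycloaddition of diazo carbonyl compounds that carry a γ-keto group, together with the use of α-alkyl-α-diazo esters under bulky dirhodium carboxylates at low temperature, where 1,2-hydride migration is held back. The oxolane ring of the ylide closes by five-membered attack of oxygen on the carbenoid carbon, and the cyclohexane ring closes by the intermolecular [3+2] cycloaddition, which delivers it as the boat of a 7-oxabicyclo[2.2.1]heptane. The new stereocentres C1 and C4 are tied to each other by the oxygen bridge, and their configuration relative to C2 and C3 is set by ethylene approaching the face of the planar ylide ring that carries the C2 methyl and the C3 hydrogen, away from the two long chains that sit cis on the other face. The step needs ylide formation to win over 1,2-hydride shift from C3, cyclopropanation of the chain alkenes and C–H insertion, which the nearby ketone oxygen, the pivalate ligands and −78 °C should secure, and it needs fast trapping of the ylide, which the high concentration of ethylene should secure. Regiochemistry does not arise because ethylene is symmetric.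

Step 12
Reactants: 21 methyl (1S,2R,3S,4R)-2-{3-[(tert-butyldimethylsilyl)oxy]propyl}-3,4-dimethyl-3-[(3E,7E)-4,8,12-trimethyl-11-methylidenetrideca-3,7-dien-1-yl]-7-oxabicyclo[2.2.1]heptane-1-carboxylate
Product: 23 1-[(1S,2R,3S,4R)-2-{3-[(tert-butyldimethylsilyl)oxy]propyl}-3,4-dimethyl-3-[(3E,7E)-4,8,12-trimethyl-11-methylidenetrideca-3,7-dien-1-yl]-7-oxabicyclo[2.2.1]heptan-1-yl]ethan-1-one, via silyl enolate 22 (not isolated)
Conditions: Me3SiCH2Li (3 equiv), pentane/THF, 0 °C; then MeOH, rt
Reagents that add atoms: (trimethylsilyl)methyllithium, [Li]C[Si](C)(C)C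
Why: addition of Me3SiCH2Li to the ester gives the α-silyl ketone, which a second equivalent deprotonates to an enolate that resists further addition, and methanolysis then removes silicon to leave the methyl ketone.

Step 13
Reactants: 23 1-[(1S,2R,3S,4R)-2-{3-[(tert-butyldimethylsilyl)oxy]propyl}-3,4-dimethyl-3-[(3E,7E)-4,8,12-trimethyl-11-methylidenetrideca-3,7-dien-1-yl]-7-oxabicyclo[2.2.1]heptan-1-yl]ethan-1-one
Product: 25 (2Z)-2-[(2S,3S,4R)-2-{3-[(tert-butyldimethylsilyl)oxy]propyl}-4-hydroxy-3,4-dimethyl-3-[(3E,7E)-4,8,12-trimethyl-11-methylidenetrideca-3,7-dien-1-yl]cyclohexylidene]propanenitrile, via metalated nitrile 24 (not isolated)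
Conditions: TosMIC, KOtBu, DME/t-BuOH, −20 to 20 °C
Reagents that add atoms: 4-toluenesulfonylmethyl isocyanide, Cc1ccc(cc1)S(=O)(=O)C[N+]#[C-]
Why: van Leusen reductive cyanation delivers the α-metalated nitrile, which should expel the strained β-oxygen bridge by E1cB instead of being protonated; in the elimination the slender linear nitrile takes the side of the substituted ring carbon C3 and the methyl the side of C5, so the (Z)-alkene and the free C1 alkoxide should result with the C1–O bond untouched.

Step 14
Reactants: 25 (2Z)-2-[(2S,3S,4R)-2-{3-[(tert-butyldimethylsilyl)oxy]propyl}-4-hydroxy-3,4-dimethyl-3-[(3E,7E)-4,8,12-trimethyl-11-methylidenetrideca-3,7-dien-1-yl]cyclohexylidene]propanenitrile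
Product: 27 (2Z)-2-[(2S,3S,4R)-4-hydroxy-2-(3-hydroxypropyl)-3,4-dimethyl-3-[(3E,7E)-4,8,12-trimethyl-11-methylidenetrideca-3,7-dien-1-yl]cyclohexylidene]propanal (CNP0226600.1), via silyl ether 26 (not isolated)
Conditions: iBu2AlH (3 equiv), toluene, −78 to −40 °C; then 1 M aq. HCl, THF, rt
Reagents that add atoms: water, O
Why: iBu2AlH should reduce the nitrile to the aldimine without changing the alkene geometry, and dilute acid then hydrolyses it to the enal and cleaves the primary silyl ether.

**Compound list**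

1 | (2E,6E)-farnesyl acetate | CC(C)=CCC/C(C)=C/CC/C(C)=C/COC(C)=O | starting material
2 | (2E,6E,10E)-12-hydroxy-3,7,11-trimethyldodeca-2,6,10-trien-1-yl acetate | OC/C(C)=C/CC/C(C)=C/CC/C(C)=C/COC(C)=O | intermediate
3 | (2E,6E,10E)-12-bromo-3,7,11-trimethyldodeca-2,6,10-trien-1-yl acetate | BrC/C(C)=C/CC/C(C)=C/CC/C(C)=C/COC(C)=O | intermediate
4 | 3-methylbutan-2-one | CC(C)C(C)=O | starting material
5 | (2E,6E,10E)-3,7,11,15-tetramethyl-14-oxohexadeca-2,6,10-trien-1-yl acetate | CC(C)C(=O)CC/C(C)=C/CC/C(C)=C/CC/C(C)=C/COC(C)=O | intermediate (not isolated)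
6 | (6E,10E,14E)-16-hydroxy-2,6,10,14-tetramethylhexadeca-6,10,14-trien-3-one | CC(C)C(=O)CC/C(C)=C/CC/C(C)=C/CC/C(C)=C/CO | intermediate
7 | (2E,6E,10E)-3,7,11,15-tetramethyl-14-methylidenehexadeca-2,6,10-trien-1-ol | C=C(CC/C(C)=C/CC/C(C)=C/CC/C(C)=C/CO)C(C)C | intermediate
8 | bromoacetic acid | OC(=O)CBr | starting material
9 | sodium 2-{[(2E,6E,10E)-3,7,11,15-tetramethyl-14-methylidenehexadeca-2,6,10-trien-1-yl]oxy}acetate | C=C(CC/C(C)=C/CC/C(C)=C/CC/C(C)=C/COCC(=O)[O-])C(C)C.[Na+] | intermediate (not isolated)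
10 | methyl 2-{[(2E,6E,10E)-3,7,11,15-tetramethyl-14-methylidenehexadeca-2,6,10-trien-1-yl]oxy}acetate | C=C(CC/C(C)=C/CC/C(C)=C/CC/C(C)=C/COCC(=O)OC)C(C)C | intermediate
11 | 4-[(tert-butyldimethylsilyl)oxy]butanal | O=CCCCO[Si](C)(C)C(C)(C)C | starting material
12 | methyl 6-[(tert-butyldimethylsilyl)oxy]-3-hydroxy-2-{[(2E,6E,10E)-3,7,11,15-tetramethyl-14-methylidenehexadeca-2,6,10-trien-1-yl]oxy}hexanoate (diastereomer mixture at C2 and C3) | C=C(CC/C(C)=C/CC/C(C)=C/CC/C(C)=C/COC(C(=O)OC)C(O)CCCO[Si](C)(C)C(C)(C)C)C(C)C | intermediate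
13 | 3-methanesulfonate of 12 | C=C(CC/C(C)=C/CC/C(C)=C/CC/C(C)=C/COC(C(=O)OC)C(OS(C)(=O)=O)CCCO[Si](C)(C)C(C)(C)C)C(C)C | intermediate (not isolated)
14 | methyl (2Z)-6-[(tert-butyldimethylsilyl)oxy]-2-{[(2E,6E,10E)-3,7,11,15-tetramethyl-14-methylidenehexadeca-2,6,10-trien-1-yl]oxy}hex-2-enoate | C=C(CC/C(C)=C/CC/C(C)=C/CC/C(C)=C/CO/C(C(=O)OC)=C\CCCO[Si](C)(C)C(C)(C)C)C(C)C | intermediate
15 | methyl (3R,4R,7E,11E)-3-{3-[(tert-butyldimethylsilyl)oxy]propyl}-4-ethenyl-4,8,12,16-tetramethyl-15-methylidene-2-oxoheptadeca-7,11-dienoate | C=C(CC/C(C)=C/CC/C(C)=C/CC[C@@](C=C)(C)[C@@H](CCCO[Si](C)(C)C(C)(C)C)C(=O)C(=O)OC)C(C)C | intermediate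
16 | methyl (3R,4S,7E,11E)-4-acetyl-3-{3-[(tert-butyldimethylsilyl)oxy]propyl}-4,8,12,16-tetramethyl-15-methylidene-2-oxoheptadeca-7,11-dienoate | C=C(CC/C(C)=C/CC/C(C)=C/CC[C@@](C(C)=O)(C)[C@@H](CCCO[Si](C)(C)C(C)(C)C)C(=O)C(=O)OC)C(C)C | intermediate
17 | 2-(4-methylbenzenesulfonylhydrazone) of 16 | C=C(CC/C(C)=C/CC/C(C)=C/CC[C@@](C(C)=O)(C)[C@@H](CCCO[Si](C)(C)C(C)(C)C)C(=NNS(=O)(=O)c1ccc(C)cc1)C(=O)OC)C(C)C | intermediate (not isolated)
18 | methyl (3R,4S,7E,11E)-4-acetyl-2-diazo-3-{3-[(tert-butyldimethylsilyl)oxy]propyl}-4,8,12,16-tetramethyl-15-methylideneheptadeca-7,11-dienoate | C=C(CC/C(C)=C/CC/C(C)=C/CC[C@@](C(C)=O)(C)[C@@H](CCCO[Si](C)(C)C(C)(C)C)C(=[N+]=[N-])C(=O)OC)C(C)C | intermediate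
19 | ethylene | C=C | starting material
20 | five-membered cyclic carbonyl ylide (oxolan-1-ium-2-ide carrying the ester on the ylide carbon and the methyl on the oxocarbenium carbon; the two stereocentres as in 18) | C=C(CC/C(C)=C/CC/C(C)=C/CC[C@@]1(C)[C@@H](CCCO[Si](C)(C)C(C)(C)C)[C-](C(=O)OC)[O+]=C1C)C(C)C | intermediate (not isolated)
21 | methyl (1S,2R,3S,4R)-2-{3-[(tert-butyldimethylsilyl)oxy]propyl}-3,4-dimethyl-3-[(3E,7E)-4,8,12-trimethyl-11-methylidenetrideca-3,7-dien-1-yl]-7-oxabicyclo[2.2.1]heptane-1-carboxylate | C=C(CC/C(C)=C/CC/C(C)=C/CC[C@@]1(C)[C@@H](CCCO[Si](C)(C)C(C)(C)C)[C@]2(C(=O)OC)CC[C@@]1(C)O2)C(C)C | intermediate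
22 | lithium enolate of the bridgehead (trimethylsilyl)acetyl ketone | C=C(CC/C(C)=C/CC/C(C)=C/CC[C@@]1(C)[C@@H](CCCO[Si](C)(C)C(C)(C)C)[C@]2(C([O-])=C[Si](C)(C)C)CC[C@@]1(C)O2)C(C)C.[Li+] | intermediate (not isolated)
23 | 1-[(1S,2R,3S,4R)-2-{3-[(tert-butyldimethylsilyl)oxy]propyl}-3,4-dimethyl-3-[(3E,7E)-4,8,12-trimethyl-11-methylidenetrideca-3,7-dien-1-yl]-7-oxabicyclo[2.2.1]heptan-1-yl]ethan-1-one | C=C(CC/C(C)=C/CC/C(C)=C/CC[C@@]1(C)[C@@H](CCCO[Si](C)(C)C(C)(C)C)[C@]2(C(C)=O)CC[C@@]1(C)O2)C(C)C | intermediate
24 | potassium salt of the metalated bridgehead propanenitrile (keteniminate) | C=C(CC/C(C)=C/CC/C(C)=C/CC[C@@]1(C)[C@@H](CCCO[Si](C)(C)C(C)(C)C)[C@]2(C(C)=C=[N-])CC[C@@]1(C)O2)C(C)C.[K+] | intermediate (not isolated)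
25 | (2Z)-2-[(2S,3S,4R)-2-{3-[(tert-butyldimethylsilyl)oxy]propyl}-4-hydroxy-3,4-dimethyl-3-[(3E,7E)-4,8,12-trimethyl-11-methylidenetrideca-3,7-dien-1-yl]cyclohexylidene]propanenitrile | C=C(CC/C(C)=C/CC/C(C)=C/CC[C@@]1(C)[C@@H](CCCO[Si](C)(C)C(C)(C)C)/C(=C(/C)C#N)CC[C@@]1(C)O)C(C)C | intermediate
26 | tert-butyldimethylsilyl ether of the target at the primary hydroxyl | C=C(CC/C(C)=C/CC/C(C)=C/CC[C@@]1(C)[C@@H](CCCO[Si](C)(C)C(C)(C)C)/C(=C(/C)C=O)CC[C@@]1(C)O)C(C)C | intermediate (not isolated)
27 | (2Z)-2-[(2S,3S,4R)-4-hydroxy-2-(3-hydroxypropyl)-3,4-dimethyl-3-[(3E,7E)-4,8,12-trimethyl-11-methylidenetrideca-3,7-dien-1-yl]cyclohexylidene]propanal | C=C(CC/C(C)=C/CC/C(C)=C/CC[C@@]1(C)[C@@H](CCCO)/C(=C(/C)C=O)CC[C@@]1(C)O)C(C)C | target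

**Totals**

Total step count: 14. Longest linear sequence: 14 steps (from 1; compounds 4, 8, 11 and 19 are purchased).

**Steps most likely to fail, with fallbacks**

1. The cycloaddition (step 11). The carbenoid may undergo 1,2-hydride migration from the neighbouring methine before the ketone oxygen closes the ylide. The ylide may also be intercepted too slowly by unactivated ethylene and decay by proton transfer from its C-methyl group or by dimerisation. The fallback sets out from 18 and uses an activated ethylene equivalent. The same dirhodium-catalysed ylide formation is run in the presence of nitroethylene, which the nucleophilic ylide carbon should attack much faster, to give the nitro cycloadduct F1 (nitro group on the ring CH2 next to the methyl-bearing bridgehead, both epimers). Radical denitration with Bu3SnH and AIBN in toluene at 110 °C then removes the nitro group. Because this passes through a carbon radical and not a carbanion, the β-oxygen bridge should not be expelled, and the route is rejoined at 21.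

2. The asymmetric rearrangement (step 8). The allyl terminus is a tertiary centre, so a dissociative ion-pair pathway may erode enantio- and diastereoselectivity. The copper-bound α-keto ester product may also undergo a carbonyl-ene cyclisation onto the chain alkene. The fallback sets out from 14 and replaces asymmetric catalysis by resolution. Heating 14 without catalyst in 1,2-dichloroethane at 80 °C should give the racemic keto ester F2 with the same relative configuration through the chair transition state. A ketoreductase, selected by screening and run with NADPH recycling (glucose dehydrogenase, glucose, buffer with co-solvent), then reduces only the unwanted enantiomer to the hydroxy ester F3. The unreduced enantiomer is recovered, which rejoins the route at 15.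

3. The cyanation and ring-opening (step 13). The basic TosMIC anion may enolise the hindered methyl ketone instead of adding to it, and protonation of the metalated nitrile may leave the bridge unopened. The fallback sets out from 23 and uses a different one-carbon homologation. Wittig reaction with Ph3P(CH2OMe)Cl and KN(SiMe3)2 in THF should give the enol ether F4 as an E/Z mixture. Dilute aqueous HCl in THF then hydrolyses the enol ether to the β-alkoxy aldehyde, whose enol expels the oxygen bridge; the small vinylic CH is expected to lie beside C3 in the elimination. The same acid cleaves the silyl ether, so the route is rejoined directly at 27.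

**Further compounds**

F1 | step 11 | methyl 2-{3-[(tert-butyldimethylsilyl)oxy]propyl}-3,4-dimethyl-5-nitro-3-[(3E,7E)-4,8,12-trimethyl-11-methylidenetrideca-3,7-dien-1-yl]-7-oxabicyclo[2.2.1]heptane-1-carboxylate (ring configuration as in 21, both nitro epimers) | C=C(CC/C(C)=C/CC/C(C)=C/CC[C@@]1(C)[C@@H](CCCO[Si](C)(C)C(C)(C)C)[C@]2(C(=O)OC)CC([N+](=O)[O-])[C@@]1(C)O2)C(C)C
F2 | step 8 | racemic methyl (3R*,4R*,7E,11E)-3-{3-[(tert-butyldimethylsilyl)oxy]propyl}-4-ethenyl-4,8,12,16-tetramethyl-15-methylidene-2-oxoheptadeca-7,11-dienoate (racemate of 15, one enantiomer drawn) | C=C(CC/C(C)=C/CC/C(C)=C/CC[C@@](C=C)(C)[C@@H](CCCO[Si](C)(C)C(C)(C)C)C(=O)C(=O)OC)C(C)C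
F3 | step 8 | methyl (3S,4S,7E,11E)-3-{3-[(tert-butyldimethylsilyl)oxy]propyl}-4-ethenyl-2-hydroxy-4,8,12,16-tetramethyl-15-methylideneheptadeca-7,11-dienoate (reduced antipode, carbinol configuration as set by the enzyme, not assigned) | C=C(CC/C(C)=C/CC/C(C)=C/CC[C@](C=C)(C)[C@H](CCCO[Si](C)(C)C(C)(C)C)C(O)C(=O)OC)C(C)C
F4 | step 13 | tert-butyl{3-[(1S,2R,3S,4R)-1-(1-methoxyprop-1-en-2-yl)-3,4-dimethyl-3-[(3E,7E)-4,8,12-trimethyl-11-methylidenetrideca-3,7-dien-1-yl]-7-oxabicyclo[2.2.1]heptan-2-yl]propoxy}dimethylsilane (E/Z mixture at the enol ether) | C=C(CC/C(C)=C/CC/C(C)=C/CC[C@@]1(C)[C@@H](CCCO[Si](C)(C)C(C)(C)C)[C@]2(C(C)=COC)CC[C@@]1(C)O2)C(C)C
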